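**Retrosynthetic overview**
1. The C14–O ester (Steglich) and the C6'=C7' alkene (cross-metathesis) are disconnected first; the C7–C8 bond is made late by a substrate-controlled boron aldol between a C8–C15 methyl ketone and a C1–C7 aldehyde.
2. C9–C11 come from L-tartaric acid acetonide diacid: one CO2H is replaced photochemically by C12 (decarboxylative radical addition, C11–C12 bond), the other becomes the C9 ketone.
3. C12 and C14 are set with a δ-lactone made from (R)-propylene oxide as a stereodirecting tether; its carbonyl carbon is then excised by photochemical hydrodecarboxylation, leaving the C12 methyl group.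
4. C5 comes from L-malic acid (acetal-relayed α-methylation); C9' comes from L-leucine (α-chloro aldehyde), which also controls C8' (anti-chlorohydrin).
5. Ring order: the temporary δ-lactone is formed in step 2 and opened in step 6; the only ring of the target, the oxirane, is closed in the last step.

Assumption: (R)-propylene oxide, dimethyl 2,3-O-isopropylidene-L-tartrate, L-leucine and L-malic acid are the bought chiral materials. Locants in the text: polyol chain C1 (terminal =CH2) to C15 (C5 tertiary carbinol, C9 ketone, C14 ester carbinol); acyl chain C1' to C9' (C8'/C9' oxirane).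

**Step 1**
Reactants: 1 (R)-2-methyloxirane; 2 ethyl prop-2-ynoate
Product: 4 ethyl (5R)-5-hydroxyhex-2-ynoate, via lithium acetylide 3 (not isolated)
Conditions: n-BuLi, THF, −78 °C; then BF3·OEt2 and 1, −78 °C; H2O
Reagents that add atoms: n-butyllithium [Li]CCCC (Li of 3 only)
Why: BF3-promoted opening of the terminal epoxide at its CH2 carbon by the lithium acetylide (Yamaguchi–Hirao alkynylation) leaves the bought stereocentre untouched.

**Step 2**
Reactants: 4 ethyl (5R)-5-hydroxyhex-2-ynoate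
Product: 6 (6R)-6-methyl-5,6-dihydro-2H-pyran-2-one, via Z-hydroxy enoate 5 (not isolated)
Conditions: H2 (1 atm), Lindlar Pd, quinoline, EtOAc, rt; then TsOH (cat.), PhH, 50 °C
Reagents that add atoms: none
Why: Lindlar semihydrogenation gives the Z-enoate, which lactonises with loss of ethanol; the stereocentre is not involved.

**Step 3**
Reactants: 7 dimethyl (4R,5R)-2,2-dimethyl-1,3-dioxolane-4,5-dicarboxylate
Product: 8 (4R,5R)-2,2-dimethyl-1,3-dioxolane-4,5-dicarboxylic acid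
Conditions: LiOH·H2O (2.5 equiv), THF/H2O, 0 °C to rt; then 1 M HCl to pH 2
Reagents that add atoms: lithium hydroxide [Li+].[OH-]
Why: Saponification of both esters; the trans-dioxolane is the stable arrangement, so the stereocentres are not at risk.

**Step 4**
Reactants: 8 (4R,5R)-2,2-dimethyl-1,3-dioxolane-4,5-dicarboxylic acid; 6 (6R)-6-methyl-5,6-dihydro-2H-pyran-2-one
Product: 9 (4R,5S)-2,2-dimethyl-5-[(2R,4R)-2-methyl-6-oxooxan-4-yl]-1,3-dioxolane-4-carboxylic acid
Conditions: 8 (3 equiv), Cs2CO3 (1.5 equiv), 4CzIPN (2 mol%), DMSO, 450 nm LEDs, 25 °C, degassed; work-up at pH 3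
Reagents that add atoms: none
Why: Proposed new method: single (desymmetrising) photoredox decarboxylation of the C2-symmetric diacid as its mono-caesium salt (carboxylate oxidised by excited 4CzIPN, loss of CO2) gives the dioxolan-4-yl radical, which adds trans to the remaining carboxyl group (C11, tartrate configuration retained) and to C4 of lactone 6 by axial attack anti to the 6-methyl group (C12, 4,6-trans), after which the α-acyl radical is reduced by the catalyst radical anion and protonated; the excess of cheap diacid suppresses a second decarboxylation of the product; the closest known reactions are the photoredox decarboxylative Giese addition of α-alkoxy acids and Barton-ester additions of tartrate half-ester radicals, neither shown on a free C2-symmetric diacid or with a chiral dihydropyranone as a traceless stereodirecting acceptor.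

**Step 5**
Reactants: 9 (4R,5S)-2,2-dimethyl-5-[(2R,4R)-2-methyl-6-oxooxan-4-yl]-1,3-dioxolane-4-carboxylic acid
Product: 11 (4R,6R)-4-[(4S,5R)-5-acetyl-2,2-dimethyl-1,3-dioxolan-4-yl]-6-methyloxan-2-one, via acid chloride 10 (not isolated)
Conditions: 1-chloro-N,N,2-trimethylprop-1-en-1-amine, CH2Cl2, 0 °C to rt; then MeMgBr (1.05 equiv), Fe(acac)3 (3 mol%), THF, −78 °C
Reagents that add atoms: 1-chloro-N,N,2-trimethylprop-1-en-1-amine CC(C)=C(Cl)N(C)C (Cl of 10 only); methylmagnesium bromide C[Mg]Br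
Why: Neutral acid chloride formation and iron-catalysed acyl chloride–Grignard coupling give the methyl ketone faster than the lactone reacts at −78 °C; the trans-dioxolane centre is the stable epimer.

**Step 6**
Reactants: 11 (4R,6R)-4-[(4S,5R)-5-acetyl-2,2-dimethyl-1,3-dioxolan-4-yl]-6-methyloxan-2-one
Product: 13 1-{(4R,5S)-5-[(2S,4R)-4-hydroxypentan-2-yl]-2,2-dimethyl-1,3-dioxolan-4-yl}ethan-1-one, via lithium hydroxy carboxylate 12 (not isolated)
Conditions: LiOH (1.1 equiv), THF/H2O, 0 °C; evaporate; then 9-mesityl-10-phenylacridinium BF4 (5 mol%), (PhS)2 (10 mol%), CF3CH2OH, 450 nm LEDs, rt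
Reagents that add atoms: lithium hydroxide [Li+].[OH-] (Li and one O of 12 only)
Why: Lactone saponification followed by acridinium-photoredox hydrodecarboxylation (carboxylate oxidation, CO2 loss, H-atom transfer from thiophenol) turns the tether CH2CO2 group into the C12 methyl group and frees the C14 hydroxyl without touching a stereocentre.

**Step 7**
Reactants: 14 pent-4-enal; 15 2-methylpropanedioic acid
Product: 16 (2E)-2-methylhepta-2,6-dienoic acid
Conditions: pyridine, piperidine (cat.), 90 °C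
Reagents that add atoms: none
Why: Knoevenagel–Doebner condensation with decarboxylation gives the E-configured 2-methyl-2-enoic acid.

**Step 8**
Reactants: 13 1-{(4R,5S)-5-[(2S,4R)-4-hydroxypentan-2-yl]-2,2-dimethyl-1,3-dioxolan-4-yl}ethan-1-one; 16 (2E)-2-methylhepta-2,6-dienoic acid
Product: 17 (2R,4S)-4-[(4S,5R)-5-acetyl-2,2-dimethyl-1,3-dioxolan-4-yl]pentan-2-yl (2E)-2-methylhepta-2,6-dienoate
Conditions: DCC, DMAP (cat.), CH2Cl2, 0 °C to rt
Reagents that add atoms: none
Why: Steglich esterification of the only free hydroxyl, with retention at C14.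

**Step 9**
Reactants: 17 (2R,4S)-4-[(4S,5R)-5-acetyl-2,2-dimethyl-1,3-dioxolan-4-yl]pentan-2-yl (2E)-2-methylhepta-2,6-dienoate
Product: 18 (2R,4S,5S,6R)-5,6-dihydroxy-4-methyl-7-oxooctan-2-yl (2E)-2-methylhepta-2,6-dienoate
Conditions: 2 M HCl, THF, 45 °C
Reagents that add atoms: none
Why: Acid hydrolysis of the acetonide is done here, before any acid-labile group is present.

**Step 10**
Reactants: 19 L-leucine
Product: 20 (2S)-2-chloro-4-methylpentanoic acid
Conditions: NaNO2, 5 M HCl, 0 °C to rt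
Reagents that add atoms: hydrochloric acid Cl
Why: Diazotisation with double inversion through the α-lactone gives the α-chloro acid with net retention.

**Step 11**
Reactants: 20 (2S)-2-chloro-4-methylpentanoic acid
Product: 21 (2S)-2-chloro-4-methylpentan-1-ol
Conditions: BH3·THF, THF, 0 °C to rt; then MeOH
Reagents that add atoms: none
Why: Chemoselective borane reduction of the acid; the C–Cl stereocentre is untouched.

**Step 12**
Reactants: 21 (2S)-2-chloro-4-methylpentan-1-ol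
Product: 23 (3R,4S)-4-chloro-6-methylhept-1-en-3-ol, via chloro aldehyde 22 (not isolated)
Conditions: Dess–Martin periodinane, CH2Cl2, 0 °C; filter and concentrate cold; then CH2=CHMgBr, THF, −78 °C; H2O
Reagents that add atoms: vinylmagnesium bromide C=C[Mg]Br
Why: Dess–Martin oxidation gives the labile α-chloro aldehyde, used at once, and Cornforth–Evans-controlled Grignard addition (attack anti to C–Cl in the dipole-opposed conformer) gives the 1,2-anti chlorohydrin, setting C8' from C9'.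

**Step 13**
Reactants: 18 (2R,4S,5S,6R)-5,6-dihydroxy-4-methyl-7-oxooctan-2-yl (2E)-2-methylhepta-2,6-dienoate; 23 (3R,4S)-4-chloro-6-methylhept-1-en-3-ol
Product: 24 (2R,4S,5S,6R)-5,6-dihydroxy-4-methyl-7-oxooctan-2-yl (2E,6E,8R,9S)-9-chloro-8-hydroxy-2,11-dimethyldodeca-2,6-dienoate
Conditions: 23 (3 equiv), Hoveyda–Grubbs II (5 mol%), CH2Cl2, 40 °C
Reagents that add atoms: none
Why: Olefin cross-metathesis of the terminal alkene with the allylic alcohol gives the E-alkene; the trisubstituted enoate is inert.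

**Step 14**
Reactants: 24 (2R,4S,5S,6R)-5,6-dihydroxy-4-methyl-7-oxooctan-2-yl (2E,6E,8R,9S)-9-chloro-8-hydroxy-2,11-dimethyldodeca-2,6-dienoate
Product: 25 (2R,4S,5S,6R)-4-methyl-7-oxo-5,6-bis[(triethylsilyl)oxy]octan-2-yl (2E,6E,8R,9S)-9-chloro-2,11-dimethyl-8-[(triethylsilyl)oxy]dodeca-2,6-dienoate
Conditions: TESCl, imidazole, DMAP (cat.), DMF, 0 °C to rt
Reagents that add atoms: chlorotriethylsilane CC[Si](CC)(CC)Cl
Why: Silylation of the three secondary hydroxyls; non-chelating silyl ethers are wanted for the aldol and are removed by fluoride at the end.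

**Step 15**
Reactants: 26 L-malic acid; 27 2,2-dimethylpropanal
Product: 28 [(2S,4S)-2-tert-butyl-5-oxo-1,3-dioxolan-4-yl]acetic acid
Conditions: TsOH (cat.), H2SO4 (cat.), pentane, reflux (Dean–Stark); recrystallise
Reagents that add atoms: none
Why: Acetalisation of the α-hydroxy acid gives the cis-dioxolanone, so the malic acid stereocentre sets the acetal centre (self-regeneration of stereocentres).

**Step 16**
Reactants: 28 [(2S,4S)-2-tert-butyl-5-oxo-1,3-dioxolan-4-yl]acetic acid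
Product: 30 [(2S,4S)-2-tert-butyl-4-methyl-5-oxo-1,3-dioxolan-4-yl]acetic acid, via dilithium enolate 29 (not isolated)
Conditions: LiHMDS (2.2 equiv), THF, −78 °C; MeI, −78 to −30 °C; 1 M HCl
Reagents that add atoms: lithium bis(trimethylsilyl)amide [Li]N([Si](C)(C)C)[Si](C)(C)C (Li of 29 only); iodomethane CI
Why: Enolate alkylation trans to the tert-butyl group, controlled by the acetal centre, puts methyl where the hydrogen was (net retention), giving C5.

**Step 17**
Reactants: 30 [(2S,4S)-2-tert-butyl-4-methyl-5-oxo-1,3-dioxolan-4-yl]acetic acid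
Product: 32 (3S)-3-hydroxy-3-methyloxolan-2-one, via hydroxyethyl dioxolanone 31 (not isolated)
Conditions: BH3·THF, THF, 0 °C to rt; MeOH; then TsOH (cat.), CH2Cl2, rt
Reagents that add atoms: none
Why: Borane reduces only the free acid, and the new primary alcohol transacylates onto the dioxolanone to give the γ-lactone with loss of pivalaldehyde; the quaternary centre is untouched.

**Step 18**
Reactants: 32 (3S)-3-hydroxy-3-methyloxolan-2-one
Product: 33 (3S)-3-methyl-3-[(triethylsilyl)oxy]oxolan-2-one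
Conditions: TESOTf, 2,6-lutidine, CH2Cl2, −78 to 0 °C
Reagents that add atoms: triethylsilyl trifluoromethanesulfonate CC[Si](CC)(CC)OS(=O)(=O)C(F)(F)F
Why: Silyl triflate silylation of the hindered tertiary hydroxyl; no stereocentre is touched.

**Step 19**
Reactants: 33 (3S)-3-methyl-3-[(triethylsilyl)oxy]oxolan-2-one
Product: 34 (3S)-3-methyl-3-[(triethylsilyl)oxy]oxolan-2-ol
Conditions: DIBAL-H (1.1 equiv), CH2Cl2, −78 °C; aq. Rochelle salt
Reagents that add atoms: none
Why: DIBAL-H half-reduction of the lactone stops at the lactol (anomer mixture) at −78 °C.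

**Step 20**
Reactants: 34 (3S)-3-methyl-3-[(triethylsilyl)oxy]oxolan-2-ol
Product: 35 (2E,4S)-6-hydroxy-2,4-dimethyl-4-[(triethylsilyl)oxy]hex-2-enal
Conditions: Ph3P=C(CH3)CHO (1.5 equiv), toluene, 90 °C
Reagents that add atoms: 2-(triphenyl-λ5-phosphanylidene)propanal CC(C=O)=P(c1ccccc1)(c1ccccc1)c1ccccc1
Why: Wittig olefination of the open hydroxy-aldehyde form with the stabilised formyl ylide gives the E-configured 2-methyl enal.

**Step 21**
Reactants: 35 (2E,4S)-6-hydroxy-2,4-dimethyl-4-[(triethylsilyl)oxy]hex-2-enal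
Product: 36 (3S,4E)-3,5-dimethyl-3-[(triethylsilyl)oxy]hepta-4,6-dien-1-ol
Conditions: Ph3PCH3Br (3 equiv), KOtBu (2.8 equiv), THF, 0 °C to rt
Reagents that add atoms: methyltriphenylphosphonium bromide C[P+](c1ccccc1)(c1ccccc1)c1ccccc1.[Br-]
Why: Wittig methylenation of the enal completes the E-diene without touching the trisubstituted alkene.

**Step 22**
Reactants: 36 (3S,4E)-3,5-dimethyl-3-[(triethylsilyl)oxy]hepta-4,6-dien-1-ol
Product: 37 (3S,4E)-3,5-dimethyl-3-[(triethylsilyl)oxy]hepta-4,6-dienal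
Conditions: Dess–Martin periodinane, pyridine, CH2Cl2, 0 °C
Reagents that add atoms: none
Why: Buffered Dess–Martin oxidation of the primary alcohol is tolerated by the diene and the tertiary silyl ether.

**Step 23**
Reactants: 25 (2R,4S,5S,6R)-4-methyl-7-oxo-5,6-bis[(triethylsilyl)oxy]octan-2-yl (2E,6E,8R,9S)-9-chloro-2,11-dimethyl-8-[(triethylsilyl)oxy]dodeca-2,6-dienoate; 37 (3S,4E)-3,5-dimethyl-3-[(triethylsilyl)oxy]hepta-4,6-dienal
Product: 39 (2R,4S,5S,6R,9R,11S,12E)-9-hydroxy-4,11,13-trimethyl-7-oxo-5,6,11-tris[(triethylsilyl)oxy]pentadeca-12,14-dien-2-yl (2E,6E,8R,9S)-9-chloro-2,11-dimethyl-8-[(triethylsilyl)oxy]dodeca-2,6-dienoate, via boron enolate 38 (not isolated)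
Conditions: (c-Hex)2BCl (1.5 equiv), Et3N (1.8 equiv), Et2O, −78 to 0 °C; then 37 (1.4 equiv), −78 to −20 °C; pH 7 buffer, MeOH, H2O2, 0 °C
Reagents that add atoms: chlorodicyclohexylborane ClB(C1CCCCC1)C1CCCCC1 (boron group of 38 only)
Why: Boron aldol of the methyl-side enolate through a chair transition state, in which 1,4-induction from the C10 silyloxy centre (C–OSi anti to the enolate C–O, attack anti to C11) is expected to give the 1,4-syn (7R) adduct, the β-silyloxy groups of both partners exerting little control.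

**Step 24**
Reactants: 39 (2R,4S,5S,6R,9R,11S,12E)-9-hydroxy-4,11,13-trimethyl-7-oxo-5,6,11-tris[(triethylsilyl)oxy]pentadeca-12,14-dien-2-yl (2E,6E,8R,9S)-9-chloro-2,11-dimethyl-8-[(triethylsilyl)oxy]dodeca-2,6-dienoate
Product: 41 (2R,4S,5S,6R,9R,11S,12E)-5,6,9,11-tetrahydroxy-4,11,13-trimethyl-7-oxopentadeca-12,14-dien-2-yl (2E,6E)-2-methyl-7-[(2R,3R)-3-(2-methylpropyl)oxiran-2-yl]hepta-2,6-dienoate, via chlorohydrin pentaol 40 (not isolated)
Conditions: TBAF·3H2O (6 equiv), THF, 0 °C to rt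
Reagents that add atoms: none
Why: Fluoride removes the four triethylsilyl groups, and the allylic alkoxide freed next to the C–Cl bond closes the trans-oxirane by intramolecular SN2 with inversion at C9' (retention at C8').

**Compound list**
1 | (R)-2-methyloxirane | C[C@@H]1CO1 | starting material
2 | ethyl prop-2-ynoate | C#CC(=O)OCC | starting material
3 | ethyl 3-lithioprop-2-ynoate | [Li]C#CC(=O)OCC | intermediate
4 | ethyl (5R)-5-hydroxyhex-2-ynoate | C[C@@H](O)CC#CC(=O)OCC | intermediate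
5 | ethyl (2Z,5R)-5-hydroxyhex-2-enoate | C[C@@H](O)C/C=C\C(=O)OCC | intermediate
6 | (6R)-6-methyl-5,6-dihydro-2H-pyran-2-one | C[C@@H]1CC=CC(=O)O1 | intermediate
7 | dimethyl (4R,5R)-2,2-dimethyl-1,3-dioxolane-4,5-dicarboxylate | COC(=O)[C@@H]1OC(C)(C)O[C@H]1C(=O)OC | starting material
8 | (4R,5R)-2,2-dimethyl-1,3-dioxolane-4,5-dicarboxylic acid | OC(=O)[C@@H]1OC(C)(C)O[C@H]1C(=O)O | intermediate
9 | (4R,5S)-2,2-dimethyl-5-[(2R,4R)-2-methyl-6-oxooxan-4-yl]-1,3-dioxolane-4-carboxylic acid | OC(=O)[C@@H]1OC(C)(C)O[C@H]1[C@H]2CC(=O)O[C@H](C)C2 | intermediate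
10 | (4R,5S)-2,2-dimethyl-5-[(2R,4R)-2-methyl-6-oxooxan-4-yl]-1,3-dioxolane-4-carbonyl chloride | ClC(=O)[C@@H]1OC(C)(C)O[C@H]1[C@H]2CC(=O)O[C@H](C)C2 | intermediate
11 | (4R,6R)-4-[(4S,5R)-5-acetyl-2,2-dimethyl-1,3-dioxolan-4-yl]-6-methyloxan-2-one | CC(=O)[C@@H]1OC(C)(C)O[C@H]1[C@H]2CC(=O)O[C@H](C)C2 | intermediate
12 | lithium (3R,5R)-3-[(4S,5R)-5-acetyl-2,2-dimethyl-1,3-dioxolan-4-yl]-5-hydroxyhexanoate | CC(=O)[C@@H]1OC(C)(C)O[C@H]1[C@@H](CC(=O)[O-])C[C@@H](C)O.[Li+] | intermediate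
13 | 1-{(4R,5S)-5-[(2S,4R)-4-hydroxypentan-2-yl]-2,2-dimethyl-1,3-dioxolan-4-yl}ethan-1-one | CC(=O)[C@@H]1OC(C)(C)O[C@H]1[C@@H](C)C[C@@H](C)O | intermediate
14 | pent-4-enal | C=CCCC=O | starting material
15 | 2-methylpropanedioic acid | CC(C(=O)O)C(=O)O | starting material
16 | (2E)-2-methylhepta-2,6-dienoic acid | OC(=O)/C(C)=C/CCC=C | intermediate
17 | (2R,4S)-4-[(4S,5R)-5-acetyl-2,2-dimethyl-1,3-dioxolan-4-yl]pentan-2-yl (2E)-2-methylhepta-2,6-dienoate | CC(=O)[C@@H]1OC(C)(C)O[C@H]1[C@@H](C)C[C@@H](C)OC(=O)/C(C)=C/CCC=C | intermediate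
18 | (2R,4S,5S,6R)-5,6-dihydroxy-4-methyl-7-oxooctan-2-yl (2E)-2-methylhepta-2,6-dienoate | CC(=O)[C@H](O)[C@@H](O)[C@@H](C)C[C@@H](C)OC(=O)/C(C)=C/CCC=C | intermediate
19 | L-leucine | CC(C)C[C@H](N)C(=O)O | starting material
20 | (2S)-2-chloro-4-methylpentanoic acid | CC(C)C[C@H](Cl)C(=O)O | intermediate
21 | (2S)-2-chloro-4-methylpentan-1-ol | CC(C)C[C@H](Cl)CO | intermediate
22 | (2S)-2-chloro-4-methylpentanal | CC(C)C[C@H](Cl)C=O | intermediate
23 | (3R,4S)-4-chloro-6-methylhept-1-en-3-ol | C=C[C@@H](O)[C@@H](Cl)CC(C)C | intermediate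
24 | (2R,4S,5S,6R)-5,6-dihydroxy-4-methyl-7-oxooctan-2-yl (2E,6E,8R,9S)-9-chloro-8-hydroxy-2,11-dimethyldodeca-2,6-dienoate | CC(=O)[C@H](O)[C@@H](O)[C@@H](C)C[C@@H](C)OC(=O)/C(C)=C/CC/C=C/[C@@H](O)[C@@H](Cl)CC(C)C | intermediate
25 | (2R,4S,5S,6R)-4-methyl-7-oxo-5,6-bis[(triethylsilyl)oxy]octan-2-yl (2E,6E,8R,9S)-9-chloro-2,11-dimethyl-8-[(triethylsilyl)oxy]dodeca-2,6-dienoate | CC(=O)[C@H](O[Si](CC)(CC)CC)[C@@H](O[Si](CC)(CC)CC)[C@@H](C)C[C@@H](C)OC(=O)/C(C)=C/CC/C=C/[C@@H](O[Si](CC)(CC)CC)[C@@H](Cl)CC(C)C | intermediate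
26 | L-malic acid, (2S)-2-hydroxybutanedioic acid | OC(=O)C[C@H](O)C(=O)O | starting material
27 | 2,2-dimethylpropanal | CC(C)(C)C=O | starting material
28 | [(2S,4S)-2-tert-butyl-5-oxo-1,3-dioxolan-4-yl]acetic acid (cis) | OC(=O)C[C@@H]1O[C@H](C(C)(C)C)OC1=O | intermediate
29 | dilithium enolate-carboxylate of 28 | [Li+].[Li+].[O-]C(=O)CC1=C([O-])O[C@@H](C(C)(C)C)O1 | intermediate
30 | [(2S,4S)-2-tert-butyl-4-methyl-5-oxo-1,3-dioxolan-4-yl]acetic acid | OC(=O)C[C@]1(C)O[C@H](C(C)(C)C)OC1=O | intermediate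
31 | (2S,5S)-2-tert-butyl-5-(2-hydroxyethyl)-5-methyl-1,3-dioxolan-4-one | OCC[C@]1(C)O[C@H](C(C)(C)C)OC1=O | intermediate
32 | (3S)-3-hydroxy-3-methyloxolan-2-one | C[C@]1(O)CCOC1=O | intermediate
33 | (3S)-3-methyl-3-[(triethylsilyl)oxy]oxolan-2-one | C[C@]1(O[Si](CC)(CC)CC)CCOC1=O | intermediate
34 | (3S)-3-methyl-3-[(triethylsilyl)oxy]oxolan-2-ol (anomer mixture at C2) | C[C@]1(O[Si](CC)(CC)CC)CCOC1O | intermediate
35 | (2E,4S)-6-hydroxy-2,4-dimethyl-4-[(triethylsilyl)oxy]hex-2-enal | O=C/C(C)=C/[C@@](C)(O[Si](CC)(CC)CC)CCO | intermediate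
36 | (3S,4E)-3,5-dimethyl-3-[(triethylsilyl)oxy]hepta-4,6-dien-1-ol | C=C/C(C)=C/[C@@](C)(O[Si](CC)(CC)CC)CCO | intermediate
37 | (3S,4E)-3,5-dimethyl-3-[(triethylsilyl)oxy]hepta-4,6-dienal | C=C/C(C)=C/[C@@](C)(O[Si](CC)(CC)CC)CC=O | intermediate
38 | dicyclohexylboron enolate of 25 (methyl-side enolate) | C=C(OB(C1CCCCC1)C1CCCCC1)[C@H](O[Si](CC)(CC)CC)[C@@H](O[Si](CC)(CC)CC)[C@@H](C)C[C@@H](C)OC(=O)/C(C)=C/CC/C=C/[C@@H](O[Si](CC)(CC)CC)[C@@H](Cl)CC(C)C | intermediate
39 | (2R,4S,5S,6R,9R,11S,12E)-9-hydroxy-4,11,13-trimethyl-7-oxo-5,6,11-tris[(triethylsilyl)oxy]pentadeca-12,14-dien-2-yl (2E,6E,8R,9S)-9-chloro-2,11-dimethyl-8-[(triethylsilyl)oxy]dodeca-2,6-dienoate | C=C/C(C)=C/[C@@](C)(O[Si](CC)(CC)CC)C[C@@H](O)CC(=O)[C@H](O[Si](CC)(CC)CC)[C@@H](O[Si](CC)(CC)CC)[C@@H](C)C[C@@H](C)OC(=O)/C(C)=C/CC/C=C/[C@@H](O[Si](CC)(CC)CC)[C@@H](Cl)CC(C)C | intermediate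
40 | (2R,4S,5S,6R,9R,11S,12E)-5,6,9,11-tetrahydroxy-4,11,13-trimethyl-7-oxopentadeca-12,14-dien-2-yl (2E,6E,8R,9S)-9-chloro-8-hydroxy-2,11-dimethyldodeca-2,6-dienoate | C=C/C(C)=C/[C@@](C)(O)C[C@@H](O)CC(=O)[C@H](O)[C@@H](O)[C@@H](C)C[C@@H](C)OC(=O)/C(C)=C/CC/C=C/[C@@H](O)[C@@H](Cl)CC(C)C | intermediate
41 | (2R,4S,5S,6R,9R,11S,12E)-5,6,9,11-tetrahydroxy-4,11,13-trimethyl-7-oxopentadeca-12,14-dien-2-yl (2E,6E)-2-methyl-7-[(2R,3R)-3-(2-methylpropyl)oxiran-2-yl]hepta-2,6-dienoate | C=C/C(C)=C/[C@@](C)(O)C[C@@H](O)CC(=O)[C@H](O)[C@@H](O)[C@@H](C)C[C@@H](C)OC(=O)/C(C)=C/CC/C=C/[C@H]1O[C@@H]1CC(C)C | target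

**Totals**
Total step count: 24 (one-pot intermediates 3, 5, 10, 12, 22, 29, 31, 38 and 40 are not counted as separate steps).
Longest linear sequence: 11 steps (1, 2, 4, 5, 6, 8, 9, 13, 14, 23, 24, from (R)-2-methyloxirane); the tartrate and malic acid lines are 10 steps each.

**Three steps most likely to fail**

Step 4 (the proposed new step). The risks are a second decarboxylation of the product acid, oxidative bis-decarboxylation of the vicinal diacid to a dioxole, and only moderate 4,6-trans selectivity on the small 6-methyl lactone. The fallback uses known chemistry; it sets out from 7 and comes back at 9. Half-saponification of 7 (KOH 1 equiv, MeOH) gives the half-ester (4R,5R)-5-(methoxycarbonyl)-2,2-dimethyl-1,3-dioxolane-4-carboxylic acid F1. N-Hydroxyphthalimide, DIC and DMAP (cat.) turn it into the redox-active ester 4-(1,3-dioxoisoindolin-2-yl) 5-methyl (4R,5R)-2,2-dimethyl-1,3-dioxolane-4,5-dicarboxylate F2. Visible-light reductive decarboxylative Giese addition of F2 to 6 ([Ru(bpy)3](PF6)2 cat., Hantzsch ester, i-Pr2NEt, CH2Cl2, blue LEDs) gives methyl (4R,5S)-2,2-dimethyl-5-[(2R,4R)-2-methyl-6-oxooxan-4-yl]-1,3-dioxolane-4-carboxylate F3. LiOH hydrolyses ester and lactone to the hydroxy diacid (4R,5S)-5-[(2R,4R)-1-carboxy-4-hydroxypentan-2-yl]-2,2-dimethyl-1,3-dioxolane-4-carboxylic acid F4, which relactonises on acidification (TsOH cat., toluene, 40 °C) to 9.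

Step 23. The sense and level of 1,4-induction from the C10 silyloxy centre rest on a transition-state model, not on a direct precedent, and the C7 epimer could be formed in quantity. The fallback sets out from 25 and 37 and comes back at 39. The aldol is run as in step 23; if the C7 epimer, the (9S)-hydroxy epimer of 39 F5, is the main product, it is inverted by a Mitsunobu reaction with chloroacetic acid (PPh3, DIAD, toluene, 0 °C) to the (9R)-chloroacetate of 39 F6. The chloroacetate is then removed under near-neutral conditions (thiourea, NaHCO3, MeOH/THF, rt) to give 39.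

Step 24. Basic fluoride may cause retro-aldol cleavage of the β-hydroxy ketone or epimerisation at C10 before the epoxide has closed. The fallback sets out from 24 and comes back at 41; it closes the epoxide before the fragment union and ends with buffered acidic fluoride. K2CO3 in MeOH at 0 °C converts 24 into the epoxy diol (2R,4S,5S,6R)-5,6-dihydroxy-4-methyl-7-oxooctan-2-yl (2E,6E)-2-methyl-7-[(2R,3R)-3-(2-methylpropyl)oxiran-2-yl]hepta-2,6-dienoate F7. TESCl and imidazole give its 5,6-bis(triethylsilyl) ether F8. Enolisation with (c-Hex)2BCl and Et3N gives the dicyclohexylboron enolate of F8 F9, which adds to 37 to give the 5,6,11-tris(triethylsilyl) ether of 41 F10. HF·pyridine buffered with pyridine (THF, 0 °C) removes the three silyl groups to give 41.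

**Further compounds**
F1 | step 4 | (4R,5R)-5-(methoxycarbonyl)-2,2-dimethyl-1,3-dioxolane-4-carboxylic acid | COC(=O)[C@@H]1OC(C)(C)O[C@H]1C(=O)O
F2 | step 4 | 4-(1,3-dioxoisoindolin-2-yl) 5-methyl (4R,5R)-2,2-dimethyl-1,3-dioxolane-4,5-dicarboxylate | COC(=O)[C@@H]1OC(C)(C)O[C@H]1C(=O)ON1C(=O)c2ccccc2C1=O
F3 | step 4 | methyl (4R,5S)-2,2-dimethyl-5-[(2R,4R)-2-methyl-6-oxooxan-4-yl]-1,3-dioxolane-4-carboxylate | COC(=O)[C@@H]1OC(C)(C)O[C@H]1[C@H]2CC(=O)O[C@H](C)C2
F4 | step 4 | (4R,5S)-5-[(2R,4R)-1-carboxy-4-hydroxypentan-2-yl]-2,2-dimethyl-1,3-dioxolane-4-carboxylic acid | OC(=O)[C@@H]1OC(C)(C)O[C@H]1[C@@H](CC(=O)O)C[C@@H](C)O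
F5 | step 23 | (9S)-hydroxy epimer of 39 | C=C/C(C)=C/[C@@](C)(O[Si](CC)(CC)CC)C[C@H](O)CC(=O)[C@H](O[Si](CC)(CC)CC)[C@@H](O[Si](CC)(CC)CC)[C@@H](C)C[C@@H](C)OC(=O)/C(C)=C/CC/C=C/[C@@H](O[Si](CC)(CC)CC)[C@@H](Cl)CC(C)C
F6 | step 23 | (9R)-chloroacetate of 39 | C=C/C(C)=C/[C@@](C)(O[Si](CC)(CC)CC)C[C@@H](OC(=O)CCl)CC(=O)[C@H](O[Si](CC)(CC)CC)[C@@H](O[Si](CC)(CC)CC)[C@@H](C)C[C@@H](C)OC(=O)/C(C)=C/CC/C=C/[C@@H](O[Si](CC)(CC)CC)[C@@H](Cl)CC(C)C
F7 | step 24 | (2R,4S,5S,6R)-5,6-dihydroxy-4-methyl-7-oxooctan-2-yl (2E,6E)-2-methyl-7-[(2R,3R)-3-(2-methylpropyl)oxiran-2-yl]hepta-2,6-dienoate | CC(=O)[C@H](O)[C@@H](O)[C@@H](C)C[C@@H](C)OC(=O)/C(C)=C/CC/C=C/[C@H]1O[C@@H]1CC(C)C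
F8 | step 24 | 5,6-bis(triethylsilyl) ether of F7 | CC(=O)[C@H](O[Si](CC)(CC)CC)[C@@H](O[Si](CC)(CC)CC)[C@@H](C)C[C@@H](C)OC(=O)/C(C)=C/CC/C=C/[C@H]1O[C@@H]1CC(C)C
F9 | step 24 | dicyclohexylboron enolate of F8 | C=C(OB(C1CCCCC1)C1CCCCC1)[C@H](O[Si](CC)(CC)CC)[C@@H](O[Si](CC)(CC)CC)[C@@H](C)C[C@@H](C)OC(=O)/C(C)=C/CC/C=C/[C@H]1O[C@@H]1CC(C)C
F10 | step 24 | 5,6,11-tris(triethylsilyl) ether of 41 | C=C/C(C)=C/[C@@](C)(O[Si](CC)(CC)CC)C[C@@H](O)CC(=O)[C@H](O[Si](CC)(CC)CC)[C@@H](O[Si](CC)(CC)CC)[C@@H](C)C[C@@H](C)OC(=O)/C(C)=C/CC/C=C/[C@H]1O[C@@H]1CC(C)C
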